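## Retrosynthetic overview

1. Target ⇐ its 7‑O‑TBS ether ⇐ Rh‑catalysed asymmetric 1,4‑addition of 4‑hydroxyphenylboronic acid to 7‑(TBSO)‑6,8‑diprenylchromone (C2–aryl bond; C2 is set here).
2. Chromone ⇐ one‑flask [4+2] cycloaromatisation/cyclocondensation of a 2,4‑diprenylated 1‑methoxy‑1,3‑bis(silyloxy)diene with 5,5‑dimethoxypent‑1‑yn‑3‑one. The ester carbon becomes C8a and its carbonyl oxygen becomes O1.
3. Diene ⇐ methyl acetoacetate + 2 prenyl bromide (γ, then α), so both prenyl groups are placed before the arene exists. Ynone ⇐ methyl 3,3‑dimethoxypropanoate + ethynylmagnesium bromide.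
4. Ring order: ring A (benzene) and ring C (pyranone) form together in step 4; ring B is bought as the boronic acid.

## Assumptions

- "One operation" means one flask with no isolation; the acid in step 4 is added to the same flask after the cycloaddition.
- Every compound that contributes atoms is numbered; bases, acids, catalysts and solvents are not.
- The sense of induction in step 5 is assigned by analogy: (S)‑biaryl bisphosphines give (S)‑3‑arylcyclohexanones, and the same face of the chromone gives 2S. If the first run shows the opposite sense, the (R)‑ligand is used and nothing else changes.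
- Nothing here has been run; the route rests on known reaction types, and step 4 is a proposed combination of them.

## Route

Step 1
Reactants: 1 methyl acetoacetate; 2 prenyl bromide (1‑bromo‑3‑methylbut‑2‑ene, 2.2 equiv in two portions)
Product: 4 methyl 7‑methyl‑2‑(3‑methylbut‑2‑en‑1‑yl)‑3‑oxooct‑6‑enoate, via γ‑prenyl keto ester 3 (not isolated)
Conditions: NaH (1.1 equiv), THF, 0 °C; n‑BuLi (1.05 equiv), 0 °C; 2 (1.0 equiv), 0 °C; then 2 (1.2 equiv), rt → 45 °C
Reagents that add atoms: prenyl bromide (2), CC(C)=CCBr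
Why: Huckin–Weiler dianion alkylation: the dianion of 1 reacts only at the γ‑carbon, and the remaining β‑keto ester monoanion 3 is C‑alkylated at the α‑carbon by the second portion of allylic bromide, so both prenyl groups are placed unambiguously (the α‑stereocentre is racemic and is destroyed in step 2).

Step 2
Reactants: 4 methyl 7‑methyl‑2‑(3‑methylbut‑2‑en‑1‑yl)‑3‑oxooct‑6‑enoate; 5 tert‑butyldimethylsilyl chloride; 6 trimethylsilyl chloride
Product: 8 3‑[(tert‑butyldimethylsilyl)oxy]‑1‑methoxy‑7‑methyl‑2‑(3‑methylbut‑2‑en‑1‑yl)‑1‑[(trimethylsilyl)oxy]octa‑1,3,6‑triene, via TBS enol ether 7 (not isolated)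
Conditions: NaH (1.05 equiv), THF, 0 °C; TBSCl (1.05 equiv), 0 °C → rt; then LDA (commercial solution, 1.15 equiv), −78 °C; TMSCl (1.3 equiv), −78 → 0 °C; pentane, filter under Ar, use crude
Reagents that add atoms: tert‑butyldimethylsilyl chloride (5), CC(C)(C)[Si](C)(C)Cl; trimethylsilyl chloride (6), C[Si](C)(C)Cl
Why: Chan‑type 1,3‑bis(silyl enol ether) synthesis: O‑silylation of the sodium enolate gives β‑silyloxy enoate 7, whose γ‑CH2 is deprotonated vinylogously by LDA and trapped on the ester oxygen by TMSCl, which puts the robust TBS group on the future O7 and the labile TMS group on the future O1 (3Z geometry expected from A1,3 strain; ketene acetal geometry is irrelevant).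

Step 3
Reactants: 9 methyl 3,3‑dimethoxypropanoate; 10 N,O‑dimethylhydroxylamine hydrochloride; 11 ethynylmagnesium bromide
Product: 13 5,5‑dimethoxypent‑1‑yn‑3‑one, via Weinreb amide 12 (not isolated)
Conditions: 10 (1.5 equiv), i‑PrMgCl (3.0 equiv), THF, −20 °C; then 11 (0.5 M in THF, 2.5 equiv), −20 → 0 °C; inverse quench into cold aq. NH4Cl/HCl (pH 3–4), brief
Reagents that add atoms: ethynylmagnesium bromide (11), C#C[Mg]Br
Why: One‑pot Weinreb ketone synthesis: the magnesium amide of MeNHOMe converts ester 9 into amide 12, whose chelated tetrahedral adduct with the alkynyl Grignard stops at the ketone stage, and the cold acidic inverse quench keeps the liberated amine from adding to the ynone while the acetal survives.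

Step 4
Reactants: 8 3‑[(tert‑butyldimethylsilyl)oxy]‑1‑methoxy‑7‑methyl‑2‑(3‑methylbut‑2‑en‑1‑yl)‑1‑[(trimethylsilyl)oxy]octa‑1,3,6‑triene (1.3 equiv); 13 5,5‑dimethoxypent‑1‑yn‑3‑one
Product: 16 7‑[(tert‑butyldimethylsilyl)oxy]‑6,8‑bis(3‑methylbut‑2‑en‑1‑yl)‑4H‑chromen‑4‑one, via Diels–Alder adduct 14 (not isolated), via phenol keto acetal 15 (not isolated)
Conditions: toluene, 80 °C, sealed, Ar; then same flask: MeOH (3 equiv), CSA (10–20 mol %), 40–60 °C
Reagents that add atoms: none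
Why: Proposed new method: the electron‑rich vinylketene acetal diene 8 and the terminal ynone 13 should combine in a regioselective [4+2] (diene C4 to the unsubstituted alkyne carbon, ketene‑acetal carbon to the acyl‑bearing carbon; closest known reaction is the Brassard/Chan diene–alkyne cycloaromatisation to acylresorcinols). Acid then collapses the O‑methyl O‑silyl ketal of 14 with loss of MeOSiMe3 to give ring A (15), and the freed ortho‑phenol condenses with the β‑keto acetal (the classical chromone closure of o‑hydroxyaryl β‑keto aldehyde equivalents) to close ring C. The competing [3+3] aldol mode cannot aromatise because diene C2 carries a prenyl group; no stereocentre is formed.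

Step 5
Reactants: 16 7‑[(tert‑butyldimethylsilyl)oxy]‑6,8‑bis(3‑methylbut‑2‑en‑1‑yl)‑4H‑chromen‑4‑one; 17 4‑hydroxyphenylboronic acid (3 equiv)
Product: 18 (2S)‑7‑[(tert‑butyldimethylsilyl)oxy]‑2‑(4‑hydroxyphenyl)‑6,8‑bis(3‑methylbut‑2‑en‑1‑yl)‑2,3‑dihydro‑4H‑chromen‑4‑one
Conditions: [Rh(OH)(cod)]2 (2.5 mol %), (S)‑MeO‑F12‑BIPHEP (5.5 mol %), toluene/H2O 10:1, 40 °C
Reagents that add atoms: 4‑hydroxyphenylboronic acid (17), OB(O)c1ccc(O)cc1
Why: Hayashi–Miyaura Rh(I)‑catalysed asymmetric 1,4‑addition to a chromone: the aryl–Rh species bearing the (S)‑bisphosphine inserts C2=C3 on the face that gives 2S, and the electron‑poor ligand speeds protonation of the oxa‑π‑allyl rhodium so that β‑oxygen elimination to the chalcone does not erode yield or ee (base‑free conditions keep the hindered aryl silyl ether and the prenyl groups intact).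

Step 6
Reactants: 18 (2S)‑7‑[(tert‑butyldimethylsilyl)oxy]‑2‑(4‑hydroxyphenyl)‑6,8‑bis(3‑methylbut‑2‑en‑1‑yl)‑2,3‑dihydro‑4H‑chromen‑4‑one
Product: 19 (2S)‑7‑hydroxy‑2‑(4‑hydroxyphenyl)‑6,8‑bis(3‑methylbut‑2‑en‑1‑yl)‑2,3‑dihydro‑4H‑chromen‑4‑one
Conditions: HF·pyridine, pyridine, THF, 0 °C → rt
Reagents that add atoms: none
Why: Fluoride cleavage of the aryl silyl ether under buffered, weakly acidic conditions: no base is present, so the flavanone cannot racemise by retro‑oxa‑Michael opening, and the prenyl groups and C2 are untouched.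

## Compound list

1 | methyl acetoacetate | COC(=O)CC(C)=O | starting material
2 | prenyl bromide (1‑bromo‑3‑methylbut‑2‑ene) | CC(C)=CCBr | starting material
3 | methyl 7‑methyl‑3‑oxooct‑6‑enoate (formed as its enolate) | COC(=O)CC(=O)CCC=C(C)C | intermediate (not isolated)
4 | methyl 7‑methyl‑2‑(3‑methylbut‑2‑en‑1‑yl)‑3‑oxooct‑6‑enoate (racemic) | COC(=O)C(CC=C(C)C)C(=O)CCC=C(C)C | intermediate
5 | tert‑butyldimethylsilyl chloride | CC(C)(C)[Si](C)(C)Cl | starting material
6 | trimethylsilyl chloride | C[Si](C)(C)Cl | starting material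
7 | methyl 3‑[(tert‑butyldimethylsilyl)oxy]‑7‑methyl‑2‑(3‑methylbut‑2‑en‑1‑yl)octa‑2,6‑dienoate | COC(=O)C(CC=C(C)C)=C(O[Si](C)(C)C(C)(C)C)CCC=C(C)C | intermediate (not isolated)
8 | 3‑[(tert‑butyldimethylsilyl)oxy]‑1‑methoxy‑7‑methyl‑2‑(3‑methylbut‑2‑en‑1‑yl)‑1‑[(trimethylsilyl)oxy]octa‑1,3,6‑triene (geometric mixture at the ketene acetal) | COC(O[Si](C)(C)C)=C(CC=C(C)C)C(O[Si](C)(C)C(C)(C)C)=CCC=C(C)C | intermediate
9 | methyl 3,3‑dimethoxypropanoate | COC(=O)CC(OC)OC | starting material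
10 | N,O‑dimethylhydroxylamine hydrochloride | CNOC.Cl | starting material
11 | ethynylmagnesium bromide | C#C[Mg]Br | starting material
12 | N‑methoxy‑N‑methyl‑3,3‑dimethoxypropanamide | CON(C)C(=O)CC(OC)OC | intermediate (not isolated)
13 | 5,5‑dimethoxypent‑1‑yn‑3‑one | C#CC(=O)CC(OC)OC | intermediate
14 | 1‑{4‑[(tert‑butyldimethylsilyl)oxy]‑6‑methoxy‑3,5‑bis(3‑methylbut‑2‑en‑1‑yl)‑6‑[(trimethylsilyl)oxy]cyclohexa‑1,4‑dien‑1‑yl}‑3,3‑dimethoxypropan‑1‑one (diastereomer mixture, both centres lost on aromatisation) | COC1(O[Si](C)(C)C)C(CC=C(C)C)=C(O[Si](C)(C)C(C)(C)C)C(CC=C(C)C)C=C1C(=O)CC(OC)OC | intermediate (not isolated)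
15 | 1‑{4‑[(tert‑butyldimethylsilyl)oxy]‑2‑hydroxy‑3,5‑bis(3‑methylbut‑2‑en‑1‑yl)phenyl}‑3,3‑dimethoxypropan‑1‑one | COC(OC)CC(=O)c1cc(CC=C(C)C)c(O[Si](C)(C)C(C)(C)C)c(CC=C(C)C)c1O | intermediate (not isolated)
16 | 7‑[(tert‑butyldimethylsilyl)oxy]‑6,8‑bis(3‑methylbut‑2‑en‑1‑yl)‑4H‑chromen‑4‑one | O=c1ccoc2c(CC=C(C)C)c(O[Si](C)(C)C(C)(C)C)c(CC=C(C)C)cc12 | intermediate
17 | 4‑hydroxyphenylboronic acid | OB(O)c1ccc(O)cc1 | starting material
18 | (2S)‑7‑[(tert‑butyldimethylsilyl)oxy]‑2‑(4‑hydroxyphenyl)‑6,8‑bis(3‑methylbut‑2‑en‑1‑yl)‑2,3‑dihydro‑4H‑chromen‑4‑one | CC(C)=CCc1cc2c(c(CC=C(C)C)c1O[Si](C)(C)C(C)(C)C)O[C@H](c1ccc(O)cc1)CC2=O | intermediate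
19 | (2S)‑7‑hydroxy‑2‑(4‑hydroxyphenyl)‑6,8‑bis(3‑methylbut‑2‑en‑1‑yl)‑2,3‑dihydro‑4H‑chromen‑4‑one | CC(C)=CCc1cc2c(c(CC=C(C)C)c1O)O[C@H](c1ccc(O)cc1)CC2=O | target

## Step count

Total steps: 6. Longest linear sequence: 5 (steps 1, 2, 4, 5, 6); step 3 is a one‑step side branch.

## Steps most likely to fail, with fallbacks

**Step 4 (one‑flask cycloaromatisation/chromone closure).** The risks are a sluggish cycloaddition of the tetrasubstituted diene, collapse of the ketal with loss of silanol instead of methanol (giving a dead‑end aryl methyl ether), and acid damage to the prenyl groups or the TBS ether during the acetal condensation. The fallback separates the two ring closures and sets out from 8. Diene 8 is heated with commercial but‑3‑yn‑2‑one (toluene, 60 °C), the simplest and most reactive terminal ynone, and the adduct is aromatised with PPTS/MeOH to 1‑{4‑[(tert‑butyldimethylsilyl)oxy]‑2‑hydroxy‑3,5‑bis(3‑methylbut‑2‑en‑1‑yl)phenyl}ethan‑1‑one F1. F1 is condensed with N,N‑dimethylformamide dimethyl acetal (toluene, 90 °C) to the enaminone (E)‑1‑{4‑[(tert‑butyldimethylsilyl)oxy]‑2‑hydroxy‑3,5‑bis(3‑methylbut‑2‑en‑1‑yl)phenyl}‑3‑(dimethylamino)prop‑2‑en‑1‑one F2. F2 closes with acetic acid at room temperature, losing dimethylamine, and the route is rejoined at 16.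

**Step 5 (asymmetric 1,4‑addition).** The risks are low conversion on an electron‑rich, 8‑substituted chromone, ring opening to the chalcone, or insufficient ee. The fallback gives up catalyst control and sets out from 16. The same addition is run with ligand‑free [Rh(OH)(cod)]2 and 17, which gives the racemate: 18 together with its enantiomer (2R)‑7‑[(tert‑butyldimethylsilyl)oxy]‑2‑(4‑hydroxyphenyl)‑6,8‑bis(3‑methylbut‑2‑en‑1‑yl)‑2,3‑dihydro‑4H‑chromen‑4‑one F3. The two are separated by preparative chiral SFC; F3 is racemised with catalytic DBU and recycled, and the (2S) fraction rejoins the route at 18.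

**Step 2 (one‑pot mixed‑silyl diene).** The risks are incomplete O‑silylation with TBSCl, consumption of LDA by residual silyl chloride, or C‑silylation. The fallback changes the protecting‑group plan and sets out from 4. Keto ester 4 is converted by the classical two‑step procedure, first with TMSCl/Et3N into methyl 7‑methyl‑2‑(3‑methylbut‑2‑en‑1‑yl)‑3‑[(trimethylsilyl)oxy]octa‑2,6‑dienoate F4, then with LDA/TMSCl into 1‑methoxy‑7‑methyl‑2‑(3‑methylbut‑2‑en‑1‑yl)‑1,3‑bis[(trimethylsilyl)oxy]octa‑1,3,6‑triene F5. F5 is taken through the step‑4 operation with 13, using PPTS instead of CSA because the 7‑OH is now free next to two prenyl groups, to give 7‑hydroxy‑6,8‑bis(3‑methylbut‑2‑en‑1‑yl)‑4H‑chromen‑4‑one F6. F6 is silylated with 5 (imidazole, DMF), and the route is rejoined at 16.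

## Further compounds

F1 | step 4 | 1‑{4‑[(tert‑butyldimethylsilyl)oxy]‑2‑hydroxy‑3,5‑bis(3‑methylbut‑2‑en‑1‑yl)phenyl}ethan‑1‑one | CC(=O)c1cc(CC=C(C)C)c(O[Si](C)(C)C(C)(C)C)c(CC=C(C)C)c1O
F2 | step 4 | (E)‑1‑{4‑[(tert‑butyldimethylsilyl)oxy]‑2‑hydroxy‑3,5‑bis(3‑methylbut‑2‑en‑1‑yl)phenyl}‑3‑(dimethylamino)prop‑2‑en‑1‑one | CN(C)/C=C/C(=O)c1cc(CC=C(C)C)c(O[Si](C)(C)C(C)(C)C)c(CC=C(C)C)c1O
F3 | step 5 | (2R)‑7‑[(tert‑butyldimethylsilyl)oxy]‑2‑(4‑hydroxyphenyl)‑6,8‑bis(3‑methylbut‑2‑en‑1‑yl)‑2,3‑dihydro‑4H‑chromen‑4‑one | CC(C)=CCc1cc2c(c(CC=C(C)C)c1O[Si](C)(C)C(C)(C)C)O[C@@H](c1ccc(O)cc1)CC2=O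
F4 | step 2 | methyl 7‑methyl‑2‑(3‑methylbut‑2‑en‑1‑yl)‑3‑[(trimethylsilyl)oxy]octa‑2,6‑dienoate | COC(=O)C(CC=C(C)C)=C(O[Si](C)(C)C)CCC=C(C)C
F5 | step 2 | 1‑methoxy‑7‑methyl‑2‑(3‑methylbut‑2‑en‑1‑yl)‑1,3‑bis[(trimethylsilyl)oxy]octa‑1,3,6‑triene | COC(O[Si](C)(C)C)=C(CC=C(C)C)C(O[Si](C)(C)C)=CCC=C(C)C
F6 | step 2 | 7‑hydroxy‑6,8‑bis(3‑methylbut‑2‑en‑1‑yl)‑4H‑chromen‑4‑one | O=c1ccoc2c(CC=C(C)C)c(O)c(CC=C(C)C)cc12
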